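**Plan**

- Retrosynthesis: the phenol O–Si bond is cut last, then ring A is cut at C1–C2 and C1–C6. C1, the carbon that bears the ester carbonyl, lies between the two unsubstituted CH carbons C2 and C6, while C3, C4 and C5 carry prenyl, oxygen and prenyl. C2–C6 therefore map onto 3,5-diprenyl-4-pyranone (ring oxygen where C1 will sit, carbonyl oxygen as the future phenol), and C1 onto the carbon of an ester-stabilised phosphorane.
- The pyranone is cut to a symmetrical ketone plus two formyl carbons, and the ketone to acetonedicarboxylate plus two prenyl bromides. The phosphorane is cut to terpinen-4-ol, bromoacetyl bromide and PPh3.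
- Forward: the pyranone ring is made first (steps 1–3) and the ylide in parallel (steps 4–5). Ring A is then made out of the pyranone ring in step 6, and the silyl ether is removed in step 7.
- Stereochemistry: the only stereocentre, the (R) quaternary carbinol carbon, is bought with (R)-terpinen-4-ol. Only its O–H bond ever reacts, and no stereocentre is created in the route.

Key step: step 6

Remark: (R)-terpinen-4-ol is taken as a commercial single enantiomer of high optical purity; its enantiomeric purity should be checked before use, because nothing later in the route can correct it.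

**Step 1**
Reactants: 1 diethyl 1,3-acetonedicarboxylate; 2 prenyl bromide (2.1 equiv)
Product: 3 diethyl 2,4-bis(3-methylbut-2-en-1-yl)-3-oxopentanedioate (mixture of diastereomers)
Conditions: K2CO3 (2.5 equiv), acetone, reflux
Reagents that add atoms: none
Why: Twofold C-alkylation of a β-keto diester (acetoacetic ester type alkylation) by a reactive allylic bromide; after the first prenylation the untouched CH2 is the more acidic and less hindered site, so the second prenyl group should enter at C4 and not again at C2.

**Step 2**
Reactants: 3 diethyl 2,4-bis(3-methylbut-2-en-1-yl)-3-oxopentanedioate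
Product: 4 2,10-dimethylundeca-2,9-dien-6-one
Conditions: LiCl, H2O, DMSO, 150 °C
Reagents that add atoms: none
Why: Krapcho dealkoxycarbonylation removes both β-keto ester groups under neutral conditions, which spares the acid-sensitive trisubstituted alkenes and erases the two stereocentres of 3.

**Step 3**
Reactants: 4 2,10-dimethylundeca-2,9-dien-6-one
Product: 6 3,5-bis(3-methylbut-2-en-1-yl)-4H-pyran-4-one, via bis(hydroxymethylene) ketone 5 (not isolated)
Conditions: HCO2Et (excess), NaH (2.5 equiv), THF, 0 °C → rt; then 1 M HCl to pH 2, 0 °C → rt
Reagents that add atoms: ethyl formate, CCOC=O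
Why: Twofold crossed Claisen formylation at both α-methylene groups followed by acid-induced cyclodehydration of the 1,3,5-tricarbonyl system is the classical entry to 3,5-disubstituted 4-pyranones, and cold dilute acid should be mild enough for the prenyl groups.

**Step 4**
Reactants: 7 (R)-terpinen-4-ol; 8 bromoacetyl bromide (1.3 equiv)
Product: 9 (R)-terpinen-4-yl bromoacetate
Conditions: PhNMe2 (1.5 equiv), CH2Cl2, 0 °C → rt
Reagents that add atoms: none
Why: O-Acylation of a tertiary alcohol by an acyl bromide with N,N-dimethylaniline as acid scavenger is the standard preparation of tert-alkyl bromoacetates; the C–O bond of the carbinol is not touched, so the (R) centre is retained, and the base traps HBr before it can ionise the tertiary ester.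

**Step 5**
Reactants: 9 (R)-terpinen-4-yl bromoacetate
Product: 11 (R)-terpinen-4-yl (triphenylphosphoranylidene)acetate, via phosphonium bromide 10 (not isolated)
Conditions: PPh3, toluene, rt → 40 °C; then 1 M NaOH, CH2Cl2/H2O, 0 °C
Reagents that add atoms: triphenylphosphine, c1ccc(cc1)P(c1ccccc1)c1ccccc1
Why: SN2 quaternisation of PPh3 by the α-bromo ester and deprotonation of the acidic phosphonium salt with aqueous NaOH is the standard preparation of ester-stabilised Wittig ylides, and the hindered tertiary ester should resist saponification.

**Step 6**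
Reactants: 6 3,5-bis(3-methylbut-2-en-1-yl)-4H-pyran-4-one; 11 (R)-terpinen-4-yl (triphenylphosphoranylidene)acetate
Product: 15 (R)-terpinen-4-yl 4-(tert-butyldimethylsilyloxy)-3,5-bis(3-methylbut-2-en-1-yl)benzoate (TBS ether of the target), via silyloxypyrylium triflate 12 (not isolated), via 2H-pyranyl phosphonium triflate 13 (not isolated), via ylide dienal 14 (not isolated)
Conditions: 6 (1.1 equiv), TBSOTf (1.05 equiv), CH2Cl2, 0 °C → rt; 11 (1.0 equiv), −78 → 0 °C; Et3N (1.5 equiv), rt → 40 °C
Reagents that add atoms: tert-butyldimethylsilyl trifluoromethanesulfonate (TBSOTf), CC(C)(C)[Si](C)(C)OS(=O)(=O)C(F)(F)F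
Why: Proposed new method: TBSOTf, kept just below one equivalent per pyranone, silylates the carbonyl oxygen of 6 to the aromatic 4-silyloxypyrylium ion 12, the ylide carbon of 11 adds to its unsubstituted C2 to give the 2H-pyran phosphonium salt 13, Et3N removes the proton between phosphorus and the ester so that the C2–O bond breaks (6π electrocyclic opening of the 2H-pyran, equivalent to β-elimination of the enol oxygen) to give ylide dienal 14, and 14 closes by intramolecular Wittig olefination with loss of Ph3PO. The closest known reaction types are the conversion of pyrylium salts into benzenes by alkylidenephosphoranes or nitromethane and the C2 addition of carbon nucleophiles to 4-silyloxypyrylium ions made from 4-pyranones and silyl triflates, but their combination with an ester-stabilised ylide has not been shown. Ring A is closed as a six-membered carbocycle by 6-exo-trig attack of the ylide carbon on the aldehyde carbon (bond C1–C6, the bond C1–C2 having been made in the addition); the formyl carbon C6 and C3 are held cis across the C4=C5 bond because that bond comes from the pyran ring, the push-pull character of 14 lets the C2=C3 bond rotate into the reactive geometry, and aromatisation drives the loss of Ph3PO. No stereocentre is formed, the two centres of 13 disappear on aromatisation, and the (R) carbinol carbon of the ester is a spectator. The step needs addition at C2 or C6 and not at C4, which is secured because C2 and C6 are equivalent by the symmetry of 12 while C4 carries the silyloxy group between two prenyl groups, so that addition there is hindered and reversible. Using Et3N as the base in place of a second equivalent of ylide, and leaving no free silyl triflate, should keep the aldehyde of 14 from intermolecular olefination and the tertiary ester from silyl-triflate cleavage.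

**Step 7**
Reactants: 15 (R)-terpinen-4-yl 4-(tert-butyldimethylsilyloxy)-3,5-bis(3-methylbut-2-en-1-yl)benzoate
Product: 16 (R)-terpinen-4-yl 4-hydroxy-3,5-bis(3-methylbut-2-en-1-yl)benzoate (target, CNP0120997.1)
Conditions: Bu4NF (1.1 equiv), AcOH (1.1 equiv), THF, 0 °C
Reagents that add atoms: none
Why: Fluoride-induced cleavage of an aryl silyl ether is fast at 0 °C, the acetic acid buffer protonates the hindered phenoxide as it forms, and the tertiary benzoate and the three trisubstituted alkenes are inert to these conditions.

**Compound list**

1 | diethyl 1,3-acetonedicarboxylate (diethyl 3-oxopentanedioate) | CCOC(=O)CC(=O)CC(=O)OCC | starting material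
2 | prenyl bromide (1-bromo-3-methylbut-2-ene) | CC(C)=CCBr | starting material
3 | diethyl 2,4-bis(3-methylbut-2-en-1-yl)-3-oxopentanedioate, mixture of diastereomers | CCOC(=O)C(CC=C(C)C)C(=O)C(CC=C(C)C)C(=O)OCC | intermediate
4 | 2,10-dimethylundeca-2,9-dien-6-one | CC(C)=CCCC(=O)CCC=C(C)C | intermediate
5 | 1,5-dihydroxy-2,4-bis(3-methylbut-2-en-1-yl)penta-1,4-dien-3-one, the bis-enol of the 2,4-diformyl ketone (formed in the flask, not isolated) | O=C(C(CC=C(C)C)=CO)C(CC=C(C)C)=CO | intermediate
6 | 3,5-bis(3-methylbut-2-en-1-yl)-4H-pyran-4-one (3,5-diprenyl-4-pyranone) | O=c1c(CC=C(C)C)cocc1CC=C(C)C | intermediate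
7 | (R)-terpinen-4-ol, (1R)-4-methyl-1-(propan-2-yl)cyclohex-3-en-1-ol | CC1=CC[C@@](O)(C(C)C)CC1 | starting material
8 | bromoacetyl bromide | O=C(Br)CBr | starting material
9 | (R)-terpinen-4-yl bromoacetate, (1R)-4-methyl-1-(propan-2-yl)cyclohex-3-en-1-yl 2-bromoacetate | O=C(CBr)O[C@@]1(C(C)C)CC=C(C)CC1 | intermediate
10 | {2-oxo-2-[(1R)-4-methyl-1-(propan-2-yl)cyclohex-3-en-1-yloxy]ethyl}triphenylphosphonium bromide (formed in the flask, not isolated) | O=C(C[P+](c1ccccc1)(c1ccccc1)c1ccccc1)O[C@@]1(C(C)C)CC=C(C)CC1.[Br-] | intermediate
11 | (R)-terpinen-4-yl (triphenylphosphoranylidene)acetate | O=C(C=P(c1ccccc1)(c1ccccc1)c1ccccc1)O[C@@]1(C(C)C)CC=C(C)CC1 | intermediate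
12 | 4-(tert-butyldimethylsilyloxy)-3,5-bis(3-methylbut-2-en-1-yl)pyrylium trifluoromethanesulfonate (formed in the flask, not isolated) | CC(C)=CCc1c[o+]cc(CC=C(C)C)c1O[Si](C)(C)C(C)(C)C.[O-]S(=O)(=O)C(F)(F)F | intermediate
13 | {[4-(tert-butyldimethylsilyloxy)-3,5-bis(3-methylbut-2-en-1-yl)-2H-pyran-2-yl][(R)-terpinen-4-yloxycarbonyl]methyl}triphenylphosphonium trifluoromethanesulfonate, mixture of diastereomers at the two new carbons (formed in the flask, not isolated) | CC(C)=CCC1=COC(C(C(=O)O[C@@]2(C(C)C)CC=C(C)CC2)[P+](c2ccccc2)(c2ccccc2)c2ccccc2)C(CC=C(C)C)=C1O[Si](C)(C)C(C)(C)C.[O-]S(=O)(=O)C(F)(F)F | intermediate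
14 | (R)-terpinen-4-yl 5-(tert-butyldimethylsilyloxy)-4,6-bis(3-methylbut-2-en-1-yl)-7-oxo-2-(triphenylphosphoranylidene)hepta-3,5-dienoate, formyl carbon and chain cis across the silyloxy-bearing double bond, geometry of the other double bond mobile (formed in the flask, not isolated) | O=C/C(CC=C(C)C)=C(/O[Si](C)(C)C(C)(C)C)C(CC=C(C)C)=CC(C(=O)O[C@@]1(C(C)C)CC=C(C)CC1)=P(c1ccccc1)(c1ccccc1)c1ccccc1 | intermediate
15 | (R)-terpinen-4-yl 4-(tert-butyldimethylsilyloxy)-3,5-bis(3-methylbut-2-en-1-yl)benzoate | CC(C)=CCc1cc(C(=O)O[C@@]2(C(C)C)CC=C(C)CC2)cc(CC=C(C)C)c1O[Si](C)(C)C(C)(C)C | intermediate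
16 | (1R)-4-methyl-1-(propan-2-yl)cyclohex-3-en-1-yl 4-hydroxy-3,5-bis(3-methylbut-2-en-1-yl)benzoate | CC(C)=CCc1cc(C(=O)O[C@@]2(C(C)C)CC=C(C)CC2)cc(CC=C(C)C)c1O | target

**Step count and risks**

Total step count: 7 (compounds 5, 10, 12, 13 and 14 are not isolated). Longest linear sequence: 5 steps (1, 2, 3, 6, 7); the ylide branch (steps 4 and 5) joins at step 6.

Steps most likely to fail:

1. Step 6 (Proposed new method). Three processes could defeat it:
   - Silyl transfer from the pyrylium oxygen to the ylide oxygen would return the pyranone instead of forming the C1–C2 bond.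
   - The fully substituted ylide carbon of the open-chain intermediate may olefinate slowly, so that the chain recloses to the 2H-pyran or decomposes.
   - The tertiary ester may ionise under silyl-triflate activation.

   The fallback uses known chemistry, sets out from 7 and 2 and comes back at 15. Ring A is bought instead of made. Commercial 3,5-dibromo-4-hydroxybenzoic acid is silylated on both oxygens (TBSCl, imidazole, DMF) to tert-butyldimethylsilyl 3,5-dibromo-4-(tert-butyldimethylsilyloxy)benzoate F1. Oxalyl chloride with catalytic DMF in CH2Cl2 converts the silyl ester directly into 3,5-dibromo-4-(tert-butyldimethylsilyloxy)benzoyl chloride F2. The lithium alkoxide of 7 (n-BuLi, THF, −78 °C) is acylated by F2 to give (R)-terpinen-4-yl 3,5-dibromo-4-(tert-butyldimethylsilyloxy)benzoate F3. Prenylzinc bromide F4 (Me2C=CHCH2ZnBr), made from 2 and Zn with LiCl in THF, is then coupled twice with F3 in a linear-selective Negishi reaction (Pd(OAc)2, CPhos, THF, rt). This should give 15, which rejoins the route before step 7.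

2. Step 3. The second formylation may stall because the monoformyl enolate resists a further deprotonation, and during the acid cyclodehydration an enol oxygen may add to a protonated prenyl double bond. The fallback sets out from 4 and comes back at 6. Ketone 4 is heated with tert-butoxybis(dimethylamino)methane (neat or in toluene, 100 °C), which needs no enolate dianion and should give 1,5-bis(dimethylamino)-2,4-bis(3-methylbut-2-en-1-yl)penta-1,4-dien-3-one F5. Brief treatment with aqueous AcOH in THF at rt should hydrolyse one enamine and close the ring with loss of dimethylamine to give 6.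

3. Step 4. Acylation of the hindered tertiary O–H may be slow, HBr may ionise the tertiary ester with elimination to dienes, and the amine base may be alkylated by the bromoacetate. The fallback sets out from 7 and comes back at 11, bypassing 9 and 10. Alcohol 7 is heated with ketenylidenetriphenylphosphorane (Ph3P=C=C=O) in toluene at 80–110 °C; addition of the O–H bond across the cumulated ylide should give 11 directly, without acid, halide or base. No new compound is made on the way.

**Further compounds**

F1 | step 6 | tert-butyldimethylsilyl 3,5-dibromo-4-(tert-butyldimethylsilyloxy)benzoate | CC(C)(C)[Si](C)(C)OC(=O)c1cc(Br)c(O[Si](C)(C)C(C)(C)C)c(Br)c1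
F2 | step 6 | 3,5-dibromo-4-(tert-butyldimethylsilyloxy)benzoyl chloride | O=C(Cl)c1cc(Br)c(O[Si](C)(C)C(C)(C)C)c(Br)c1
F3 | step 6 | (R)-terpinen-4-yl 3,5-dibromo-4-(tert-butyldimethylsilyloxy)benzoate | O=C(O[C@@]1(C(C)C)CC=C(C)CC1)c1cc(Br)c(O[Si](C)(C)C(C)(C)C)c(Br)c1
F4 | step 6 | prenylzinc bromide | CC(C)=CC[Zn]Br
F5 | step 3 | 1,5-bis(dimethylamino)-2,4-bis(3-methylbut-2-en-1-yl)penta-1,4-dien-3-one | CN(C)C=C(CC=C(C)C)C(=O)C(CC=C(C)C)=CN(C)C
F0 | step 4 | none | none
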